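**Retrosynthetic overview**
1. Target 21 ⇐ HF unmasking of 20 ⇐ oxidation of a sacrificial (R)-methyl carbinol (19) to the acetyl group ⇐ protected biaryl 18.
2. Biaryl bond C7–C7′ ⇐ Suzuki coupling of silylene-protected 7-bromonepodin 16 (from nepodin 14) with dihydronaphthalene bromide 13.
3. Dihydronaphthalene ring (C1′–C2′ bond, both stereocentres) ⇐ visible-light photoredox ketyl–ene cyclisation of the o-allyl salicylaldehyde 11, steered by the (R)-carbinol bought in (R)-but-3-yn-2-ol.
4. 11 ⇐ ortho-formylation of phenol 10 ⇐ hydrozirconation/Pd coupling of alkyne 4 with benzylic bromide 7 (from 2-bromo-5-methylphenol).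
5. Ring order: all aromatic rings are bought; the only ring built is the dihydro ring (step 7); the two silylene rings are temporary.

Assumption: nepodin (musizin, 2-acetyl-1,8-dihydroxy-3-methylnaphthalene) is bought as a catalogue natural product.

**Step 1**
Reactants: 1 (R)-but-3-yn-2-ol
Product: 2 (R)-(but-3-yn-2-yloxy)triethylsilane
Conditions: TESCl, imidazole, CH2Cl2, 0 °C to rt
Reagents that add atoms: chlorotriethylsilane, CC[Si](Cl)(CC)CC
Why: Standard O-silylation of a secondary alcohol, which leaves the purchased (R) centre untouched.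

**Step 2**
Reactants: 2 (R)-(but-3-yn-2-yloxy)triethylsilane
Product: 4 (R)-triethyl(pent-3-yn-2-yloxy)silane, via lithium acetylide 3 (not isolated)
Conditions: n-BuLi, THF, −78 °C; then MeI, DMPU, −78 °C to rt
Reagents that add atoms: iodomethane, CI
Why: Acetylide alkylation of the terminal alkyne, remote from the stereocentre.

**Step 3**
Reactants: 5 2-bromo-5-methylphenol
Product: 6 2-bromo-5-methylphenyl acetate
Conditions: Ac2O, Et3N, DMAP (cat.), CH2Cl2, rt
Reagents that add atoms: acetic anhydride, CC(=O)OC(C)=O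
Why: Phenol acetylation, which removes the acidic OH and deactivates the ring towards electrophilic bromination in the next step.

**Step 4**
Reactants: 6 2-bromo-5-methylphenyl acetate
Product: 7 2-bromo-5-(bromomethyl)phenyl acetate
Conditions: NBS, AIBN (5 mol%), PhCF3, 85 °C
Reagents that add atoms: N-bromosuccinimide, O=C1CCC(=O)N1Br
Why: Wohl–Ziegler radical bromination of the only benzylic position.

**Step 5**
Reactants: 4 (R)-triethyl(pent-3-yn-2-yloxy)silane; 7 2-bromo-5-(bromomethyl)phenyl acetate
Product: 10 2-bromo-5-[(2E,4R)-2-methyl-4-(triethylsilyloxy)pent-2-en-1-yl]phenol, via alkenylzirconocene 8 (not isolated), via aryl acetate 9 (not isolated)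
Conditions: Cp2Zr(H)Cl, THF, 45 °C; then 7, Pd(PPh3)4 (5 mol%), ZnCl2 (20 mol%), rt; then K2CO3 (cat.), MeOH, 0 °C
Reagents that add atoms: none
Why: Schwartz syn-hydrozirconation puts Zr on the methyl-bearing alkyne carbon (away from the branched silyloxy carbon) to give the E-alkenyl metal, Negishi-type Pd coupling with the benzylic bromide (much faster than the aryl bromide) proceeds with retention, and methanolysis frees the phenol.

**Step 6**
Reactants: 10 2-bromo-5-[(2E,4R)-2-methyl-4-(triethylsilyloxy)pent-2-en-1-yl]phenol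
Product: 11 3-bromo-2-hydroxy-6-[(2E,4R)-2-methyl-4-(triethylsilyloxy)pent-2-en-1-yl]benzaldehyde
Conditions: MgCl2, Et3N, (CH2O)n, MeCN, 75 °C
Reagents that add atoms: paraformaldehyde (formaldehyde), C=O
Why: Magnesium-phenoxide-directed ortho-formylation (Casnati–Skattebøl), which can only occur at the single free ortho position because the other carries Br.

**Step 7**
Reactants: 11 3-bromo-2-hydroxy-6-[(2E,4R)-2-methyl-4-(triethylsilyloxy)pent-2-en-1-yl]benzaldehyde
Product: 12 (1S,2R)-7-bromo-3-methyl-2-[(1R)-1-(triethylsilyloxy)ethyl]-1,2-dihydronaphthalene-1,8-diol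
Conditions: fac-Ir(ppy)3 (2 mol%), degassed MeCN (0.01 M), 450 nm LEDs, 25 °C
Reagents that add atoms: none
Why: Proposed new method: a redox-neutral photocatalytic ketyl–ene (formal carbonyl-ene) cyclisation in which excited Ir(ppy)3 reduces the intramolecularly hydrogen-bonded salicylaldehyde by proton-coupled electron transfer to a neutral ketyl radical, this radical adds reversibly 6-endo to the less substituted alkene carbon to give the tertiary C3 radical, Ir(IV) oxidises that radical to the cation (radical–polar crossover) and the phenoxide removes the benzylic C4 proton, so the substrate is simply isomerised; the closest known chemistry is photoredox PCET ketyl–olefin coupling combined with radical–polar crossover elimination (thermal counterpart: Lewis-acid carbonyl-ene cyclisation), and the stereocentres come from a half-chair transition state with the phenol-bound C1–O bond and the E-alkene substituent both pseudo-equatorial (1,2-trans) and the new bond formed anti to the OSiEt3 group of the A(1,3)-locked (R)-carbinol (Felkin–Anh-type attack of the nucleophilic radical), giving 1S,2R.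

**Step 8**
Reactants: 12 (1S,2R)-7-bromo-3-methyl-2-[(1R)-1-(triethylsilyloxy)ethyl]-1,2-dihydronaphthalene-1,8-diol
Product: 13 di-tert-butylsilylene acetal of 12 (Si bridges O1 and O8; CIP 1S,2S,1′R, the 2R→2S change being a priority change only)
Conditions: t-Bu2Si(OTf)2, 2,6-lutidine, CH2Cl2, −20 to 0 °C
Reagents that add atoms: di-tert-butylsilyl bis(trifluoromethanesulfonate), CC(C)(C)[Si](OS(=O)(=O)C(F)(F)F)(OS(=O)(=O)C(F)(F)F)C(C)(C)C
Why: Cyclic silylene formation across the phenol/benzylic alcohol pair (six-membered ring) protects the oxidation-prone C1 carbinol and the phenol in one operation without touching the stereocentres.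

**Step 9**
Reactants: 14 nepodin
Product: 15 1-(7-bromo-1,8-dihydroxy-3-methylnaphthalen-2-yl)ethan-1-one
Conditions: NBS, i-Pr2NH (10 mol%), CH2Cl2, −78 to 0 °C
Reagents that add atoms: N-bromosuccinimide, O=C1CCC(=O)N1Br
Why: Amine-mediated ortho-selective electrophilic bromination of a phenol delivers Br next to the free 8-OH (C7), the only unsubstituted ortho position of either hydroxyl.

**Step 10**
Reactants: 15 1-(7-bromo-1,8-dihydroxy-3-methylnaphthalen-2-yl)ethan-1-one
Product: 16 1,8-O-di-tert-butylsilylene acetal of 15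
Conditions: t-Bu2Si(OTf)2, 2,6-lutidine, CH2Cl2, 0 °C to rt
Reagents that add atoms: di-tert-butylsilyl bis(trifluoromethanesulfonate), CC(C)(C)[Si](OS(=O)(=O)C(F)(F)F)(OS(=O)(=O)C(F)(F)F)C(C)(C)C
Why: Silylene protection of the peri-diol (six-membered ring) masks both naphthols for the coupling and the later oxidation.

**Step 11**
Reactants: 16 1,8-O-di-tert-butylsilylene acetal of 15; 13 di-tert-butylsilylene acetal of 12
Product: 18 C7–C7′ biaryl (13 with Br replaced by C7 of 16), via pinacol boronate 17 (not isolated)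
Conditions: Pd(dppf)Cl2 (5 mol%), B2pin2, KOAc, dioxane, 90 °C; then 13, SPhos Pd G3 (5 mol%), K3PO4, dioxane/H2O 10:1, 60 °C
Reagents that add atoms: none
Why: One-pot Miyaura borylation/Suzuki–Miyaura coupling joins the two aryl bromides at the pre-set ortho positions (a di-ortho-substituted biaryl, well within SPhos scope) without affecting the sp3 stereocentres.

**Step 12**
Reactants: 18 C7–C7′ biaryl with both silylene acetals and the triethylsilyl ether
Product: 19 secondary alcohol (18 with the OSiEt3 group converted to OH)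
Conditions: PPTS (20 mol%), MeOH/CH2Cl2 1:1, 0 °C to rt
Reagents that add atoms: none
Why: Mild acid methanolysis cleaves the unhindered secondary TES ether selectively, as the aryl-bound di-tert-butylsilylenes are stable to weak acid.

**Step 13**
Reactants: 19 secondary alcohol
Product: 20 methyl ketone (bis-silylene-protected target; ring 1′S,2′R)
Conditions: Dess–Martin periodinane, pyridine, CH2Cl2, 0 °C
Reagents that add atoms: none
Why: Buffered Dess–Martin oxidation converts the only free hydroxyl (the sacrificial carbinol) into the acetyl group under near-neutral conditions that do not enolise the new C2′–H.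

**Step 14**
Reactants: 20 methyl ketone
Product: 21 target (1′S,2′R)
Conditions: HF·pyridine, pyridine, THF, 0 °C; MeOSiMe3 quench
Reagents that add atoms: none
Why: Buffered fluoride desilylation removes both silylenes under non-basic conditions, avoiding enolate-triggered dehydration/aromatisation of the β-hydroxy ketone.

**Compound list**
1 | (R)-but-3-yn-2-ol | C#C[C@@H](C)O | starting material
2 | (R)-(but-3-yn-2-yloxy)triethylsilane | C#C[C@@H](C)O[Si](CC)(CC)CC | intermediate
3 | lithium (R)-3-(triethylsilyloxy)but-1-yn-1-ide | [Li]C#C[C@@H](C)O[Si](CC)(CC)CC | intermediate (not isolated)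
4 | (R)-triethyl(pent-3-yn-2-yloxy)silane | CC#C[C@@H](C)O[Si](CC)(CC)CC | intermediate
5 | 2-bromo-5-methylphenol | Cc1ccc(Br)c(O)c1 | starting material
6 | 2-bromo-5-methylphenyl acetate | Cc1ccc(Br)c(OC(C)=O)c1 | intermediate
7 | 2-bromo-5-(bromomethyl)phenyl acetate | BrCc1ccc(Br)c(OC(C)=O)c1 | intermediate
8 | chlorobis(cyclopentadienyl)[(2E,4R)-4-(triethylsilyloxy)pent-2-en-2-yl]zirconium | Cl[Zr](C1C=CC=C1)(C1C=CC=C1)/C(C)=C/[C@@H](C)O[Si](CC)(CC)CC | intermediate (not isolated)
9 | 2-bromo-5-[(2E,4R)-2-methyl-4-(triethylsilyloxy)pent-2-en-1-yl]phenyl acetate | CC(=O)Oc1cc(C/C(C)=C/[C@@H](C)O[Si](CC)(CC)CC)ccc1Br | intermediate (not isolated)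
10 | 2-bromo-5-[(2E,4R)-2-methyl-4-(triethylsilyloxy)pent-2-en-1-yl]phenol | Oc1cc(C/C(C)=C/[C@@H](C)O[Si](CC)(CC)CC)ccc1Br | intermediate
11 | 3-bromo-2-hydroxy-6-[(2E,4R)-2-methyl-4-(triethylsilyloxy)pent-2-en-1-yl]benzaldehyde | O=Cc1c(O)c(Br)ccc1C/C(C)=C/[C@@H](C)O[Si](CC)(CC)CC | intermediate
12 | (1S,2R)-7-bromo-3-methyl-2-[(1R)-1-(triethylsilyloxy)ethyl]-1,2-dihydronaphthalene-1,8-diol | Brc1ccc2c(c1O)[C@@H](O)[C@H]([C@@H](C)O[Si](CC)(CC)CC)C(C)=C2 | intermediate
13 | 12 with O1 and O8 bridged by Si(t-Bu)2 (1S,2S,1′R) | Brc1ccc2c(c1O[Si]5(C(C)(C)C)C(C)(C)C)[C@@H](O5)[C@H]([C@@H](C)O[Si](CC)(CC)CC)C(C)=C2 | intermediate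
14 | nepodin, 1-(1,8-dihydroxy-3-methylnaphthalen-2-yl)ethan-1-one | CC(=O)c1c(C)cc2cccc(O)c2c1O | starting material
15 | 1-(7-bromo-1,8-dihydroxy-3-methylnaphthalen-2-yl)ethan-1-one | CC(=O)c1c(C)cc2ccc(Br)c(O)c2c1O | intermediate
16 | 15 with O1 and O8 bridged by Si(t-Bu)2 | CC(=O)c1c(C)cc2ccc(Br)c3O[Si](C(C)(C)C)(C(C)(C)C)Oc1c23 | intermediate
17 | 16 with Br replaced by 4,4,5,5-tetramethyl-1,3,2-dioxaborolan-2-yl | CC(=O)c1c(C)cc2ccc(B4OC(C)(C)C(C)(C)O4)c3O[Si](C(C)(C)C)(C(C)(C)C)Oc1c23 | intermediate (not isolated)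
18 | biaryl: 13 with Br replaced by C7 of 16 (1′S,2′S, side chain R) | CC(=O)c1c(C)cc2ccc(-c4ccc5c(c4O[Si]6(C(C)(C)C)C(C)(C)C)[C@@H](O6)[C@H]([C@@H](C)O[Si](CC)(CC)CC)C(C)=C5)c3O[Si](C(C)(C)C)(C(C)(C)C)Oc1c23 | intermediate
19 | 18 with the side chain as (1R)-1-hydroxyethyl (1′S,2′S) | CC(=O)c1c(C)cc2ccc(-c4ccc5c(c4O[Si]6(C(C)(C)C)C(C)(C)C)[C@@H](O6)[C@H]([C@@H](C)O)C(C)=C5)c3O[Si](C(C)(C)C)(C(C)(C)C)Oc1c23 | intermediate
20 | 19 with the side chain oxidised to acetyl (1′S,2′R) | CC(=O)c1c(C)cc2ccc(-c4ccc5c(c4O[Si]6(C(C)(C)C)C(C)(C)C)[C@@H](O6)[C@H](C(C)=O)C(C)=C5)c3O[Si](C(C)(C)C)(C(C)(C)C)Oc1c23 | intermediate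
21 | CNP0298944.1, 1-{7-[(7R,8S)-7-acetyl-1,8-dihydroxy-6-methyl-7,8-dihydronaphthalen-2-yl]-1,8-dihydroxy-3-methylnaphthalen-2-yl}ethan-1-one (7R,8S in this name = 2′R,1′S in the ring numbering used in the steps) | CC(=O)c1c(C)cc2ccc(-c3ccc4c(c3O)[C@@H](O)[C@H](C(C)=O)C(C)=C4)c(O)c2c1O | target

**Step count:** 14 steps in total. Longest linear sequence: 10 steps (5 → 21 through steps 3–8 and 11–14; the sequence from 1 is equally long).

**Three steps most likely to fail**

Step 7 (the new photoredox ketyl–ene cyclisation). Possible failures are 5-exo instead of 6-endo closure, pinacol dimerisation, loss of the aryl bromide, or the opposite facial sense at the carbinol-bearing alkene (in which case (S)-but-3-yn-2-ol would be needed). The fallback uses known chemistry and sets out from 11: a Lewis-acid-promoted intramolecular carbonyl-ene (Prins-type) cyclisation with Me2AlCl (2.2 equiv) in CH2Cl2 at −78 to −40 °C. The aluminium phenoxide chelates the aldehyde oxygen, the trisubstituted alkene attacks C1 through the same half-chair to give the tertiary cation, and loss of the benzylic proton gives the 1,2-trans dihydronaphthalenol, returning to the route at 12 after a Rochelle-salt work-up. Any minor diastereomer is removed at 12 or 13. This fallback makes no new compound (none F0).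

Step 9 (ortho-selective bromination of nepodin; C5 or C4 bromination may compete). The fallback builds the brominated naphthalene instead of functionalising it, and sets out from 5. Magnesium-mediated ortho-formylation gives 3-bromo-2-hydroxy-6-methylbenzaldehyde F1. MOMCl/i-Pr2NEt gives 3-bromo-2-(methoxymethoxy)-6-methylbenzaldehyde F2. Oxidative esterification (I2, KOH, MeOH) gives methyl 3-bromo-2-(methoxymethoxy)-6-methylbenzoate F3. Toluate-anion annulation (LDA, THF, −78 °C, then 4-methoxypent-3-en-2-one: addition–elimination followed by Claisen ring closure) gives 1-[7-bromo-1-hydroxy-8-(methoxymethoxy)-3-methylnaphthalen-2-yl]ethan-1-one F4. HCl/MeOH removes the MOM group and the sequence comes back to the route at 15.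

Step 11 (Suzuki coupling of two ortho-silyloxy partners; aqueous base may open the aryl silylenes or protodeboronate 17). The fallback replaces the basic aqueous coupling by a neutral Stille coupling and sets out from 16. Pd(PPh3)4 and hexamethylditin in toluene at 100 °C give the 7-trimethylstannyl derivative of 16 F5. This is coupled with 13 using Pd(t-Bu3P)2 and CuI (cat.) in dry dioxane at 60 °C, returning to the route at 18.

**Further compounds**
F0 | step 7 | none | none
F1 | step 9 | 3-bromo-2-hydroxy-6-methylbenzaldehyde | Cc1ccc(Br)c(O)c1C=O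
F2 | step 9 | 3-bromo-2-(methoxymethoxy)-6-methylbenzaldehyde | COCOc1c(Br)ccc(C)c1C=O
F3 | step 9 | methyl 3-bromo-2-(methoxymethoxy)-6-methylbenzoate | COCOc1c(Br)ccc(C)c1C(=O)OC
F4 | step 9 | 1-[7-bromo-1-hydroxy-8-(methoxymethoxy)-3-methylnaphthalen-2-yl]ethan-1-one | CC(=O)c1c(C)cc2ccc(Br)c(OCOC)c2c1O
F5 | step 11 | 7-trimethylstannyl derivative of 16 | CC(=O)c1c(C)cc2ccc([Sn](C)(C)C)c3O[Si](C(C)(C)C)(C(C)(C)C)Oc1c23
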